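**Plan**

1. Numbering: ring A is the oxygenated ring (C1 OMe, C2 Br, C3 H, C4 OH, C5 O-aryl, C6 Br); ring B is the dibromophenoxy ring (C1' on the ether oxygen, C2' Br, C3' H, C4' Br, C5' H, C6' H).
2. Enabling feature: ring B carries Br, H, Br, H on C2', C3', C4', C5', the same sequence as on C3, C4, C5, C6 of 3,5-dibromo-2-pyrone. The pyrone can therefore deliver four ring B carbons with both bromines in place, and only C1' and C6' are lacking.
3. Retrosynthesis: with the C4 hydroxyl masked as a benzyl ether, ring B is cut at C1'–C2' and C5'–C6' (retro-[4+2], CO2 added back). This leaves the dibromopyrone and an ethynyl ether (C1'≡C6') on the C5 oxygen of ring A. The ynol ether goes back through the 2-bromovinyl, vinyl and 2-bromoethyl ethers to a C5 phenol; removing the C2 and C6 bromines and replacing the C5 oxygen by a formyl group (Dakin-type oxidation in the forward sense) gives 2-hydroxy-5-methoxybenzaldehyde.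
4. Forward order: ring A is bought and decorated first (benzylation, C5 oxygenation, dibromination, O-ethynylation). Ring B is built last on the ether oxygen by cycloaddition and loss of CO2, and debenzylation ends the route.
5. Stereochemistry: the target has no stereocentre; the stereo-elements met on the way (racemic dibromide, Z bromoalkene, bridgeheads of the bridged lactone) are all erased.

Key step: step 9

Remark: benzyl bromide and 1,2-dibromoethane are counted as numbered starting materials and are repeated on the reagent line; chiral intermediates are racemic and drawn as one enantiomer.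

**Route**

Step 1
Reactants: 1 coumalic acid (2-oxo-2H-pyran-5-carboxylic acid)
Product: 3 3,5-dibromo-2H-pyran-2-one, via 3-bromo-2-oxo-2H-pyran-5-carboxylic acid 2 (not isolated)
Conditions: NBS (2.5 equiv), LiOAc, MeCN–H2O, rt
Reagents that add atoms: N-bromosuccinimide, O=C1CCC(=O)N1Br
Why: The pyrone should be brominated at its nucleophilic C3 and the C5 carboxylate replaced by bromine through ipso bromodecarboxylation (Hunsdiecker-type), a known one-pot route to this dibromopyrone.

Step 2
Reactants: 4 2-hydroxy-5-methoxybenzaldehyde; 5 benzyl bromide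
Product: 6 2-(benzyloxy)-5-methoxybenzaldehyde
Conditions: BnBr, K2CO3, DMF, rt
Reagents that add atoms: benzyl bromide 5, BrCc1ccccc1
Why: Williamson etherification of the phenoxide installs a benzyl ether on the future C4 oxygen that should survive every later step until the final Lewis acid cleavage.

Step 3
Reactants: 6 2-(benzyloxy)-5-methoxybenzaldehyde
Product: 8 2-(benzyloxy)-5-methoxyphenol, via 2-(benzyloxy)-5-methoxyphenyl formate 7 (not isolated)
Conditions: mCPBA, CH2Cl2, rt; then K2CO3 (cat.), MeOH, rt
Reagents that add atoms: 3-chloroperoxybenzoic acid (mCPBA), OOC(=O)c1cccc(Cl)c1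
Why: In this Baeyer–Villiger (Dakin-type) oxidation the electron-rich aryl group with its ortho alkoxy donor migrates in preference to hydride, and mild methanolysis of the formate frees the C5 phenol.

Step 4
Reactants: 8 2-(benzyloxy)-5-methoxyphenol
Product: 10 6-(benzyloxy)-2,4-dibromo-3-methoxyphenol, via 2-(benzyloxy)-4-bromo-5-methoxyphenol 9 (not isolated)
Conditions: NBS (2.05 equiv), MeCN, 0 °C to rt
Reagents that add atoms: N-bromosuccinimide, O=C1CCC(=O)N1Br
Why: Electrophilic aromatic bromination is steered by the free C5 hydroxyl to its para position (C2) and its only open ortho position (C6), both also ortho to OMe, whereas C3 is meta to both donors and should stay untouched.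

Step 5
Reactants: 10 6-(benzyloxy)-2,4-dibromo-3-methoxyphenol; 11 1,2-dibromoethane
Product: 12 1-(benzyloxy)-3,5-dibromo-2-(2-bromoethoxy)-4-methoxybenzene
Conditions: BrCH2CH2Br (excess), K2CO3, MeCN, reflux
Reagents that add atoms: 1,2-dibromoethane 11, BrCCBr
Why: Williamson alkylation of the hindered phenoxide should proceed cleanly, a large excess of the dihalide suppressing the bis-aryl ether.

Step 6
Reactants: 12 1-(benzyloxy)-3,5-dibromo-2-(2-bromoethoxy)-4-methoxybenzene
Product: 13 1-(benzyloxy)-3,5-dibromo-2-(ethenyloxy)-4-methoxybenzene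
Conditions: KOtBu, THF, 0 °C to rt
Reagents that add atoms: none
Why: E2 dehydrobromination of a primary 2-bromoethyl aryl ether with a bulky alkoxide is the standard route to aryl vinyl ethers, and the aryl bromides are inert to KOtBu in THF at this temperature.

Step 7
Reactants: 13 1-(benzyloxy)-3,5-dibromo-2-(ethenyloxy)-4-methoxybenzene
Product: 15 1-(benzyloxy)-3,5-dibromo-2-{[(Z)-2-bromoethenyl]oxy}-4-methoxybenzene, via 1-(benzyloxy)-3,5-dibromo-2-(1,2-dibromoethoxy)-4-methoxybenzene 14 (not isolated)
Conditions: Br2 (1.0 equiv), CH2Cl2, −78 °C; then DBU, −78 °C to rt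
Reagents that add atoms: bromine, BrBr
Why: The enol ether double bond should add bromine far faster than the deactivated, fully substituted ring A reacts, and E2 loss of HBr from the α-bromo ether then gives the 2-bromovinyl ether, the cis isomer being the usual main product for 1-alkoxy-2-haloethenes (any E isomer is removed by chromatography).

Step 8
Reactants: 15 1-(benzyloxy)-3,5-dibromo-2-{[(Z)-2-bromoethenyl]oxy}-4-methoxybenzene
Product: 16 1-(benzyloxy)-3,5-dibromo-2-(ethynyloxy)-4-methoxybenzene
Conditions: KOtBu, THF, −78 to 0 °C; cold aqueous NH4Cl quench, extraction into toluene, solution used at once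
Reagents that add atoms: none
Why: Anti E2 dehydrobromination of the Z bromoenol ether (vinyl hydrogen trans to bromine) is the classical route to aryloxyacetylenes, and cold work-up with immediate use should limit polymerisation of the terminal ynol ether.

Step 9
Reactants: 16 1-(benzyloxy)-3,5-dibromo-2-(ethynyloxy)-4-methoxybenzene; 3 3,5-dibromo-2H-pyran-2-one
Product: 18 1-(benzyloxy)-3,5-dibromo-2-(2,4-dibromophenoxy)-4-methoxybenzene, via 5-aryloxy-4,7-dibromo-2-oxabicyclo[2.2.2]octa-5,7-dien-3-one 17 (not isolated)
Conditions: 3 (2.5 equiv), BHT (cat.), toluene, 60 °C, then 110 °C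
Reagents that add atoms: none
Why: Proposed new method: the electron-rich aryl ynol ether 16 and the electron-poor diene 3 should combine in an asynchronous inverse-electron-demand [4+2] cycloaddition, the nucleophilic alkyne terminus bonding to the electrophilic pyrone C6 and the oxygen-bearing alkyne carbon to pyrone C3, after which the bridged dienyl lactone 17 expels CO2 by retro-[4+2]. The closest known reaction types are the Diels-Alder reactions of 3,5-dibromo-2-pyrone with vinyl ethers, which give 5-alkoxy adducts of the same orientation, and the pyrone-alkyne cycloaddition with decarboxylation that gives benzenes. Ring B is closed by intermolecular [4+2] cycloaddition (C1'–C2' and C6'–C5' formed together) and becomes a benzene directly in the cycloreversion, so no oxidation or elimination that could expel the aryloxy group is involved. No stereocentre remains, since the two bridgehead centres of 17 are lost with CO2. The step needs regioselectivity (oxygen-bearing carbon next to the C3 bromine, that is C1' beside C2') and chemoselectivity for cycloaddition over self-reaction of the ynol ether; the first is secured by the polarity match between the ynol ether terminus and pyrone C6, the second by an excess of the pyrone and a moderate initial temperature.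

Step 10
Reactants: 18 1-(benzyloxy)-3,5-dibromo-2-(2,4-dibromophenoxy)-4-methoxybenzene
Product: 20 3,5-dibromo-2-(2,4-dibromophenoxy)-4-methoxyphenol, via dichloro(aryloxy)borane 19 (not isolated)
Conditions: BCl3, C6HMe5, CH2Cl2, −78 °C; then MeOH
Reagents that add atoms: none
Why: Lewis acid debenzylation with BCl3 and pentamethylbenzene as cation scavenger should cleave the aryl benzyl ether at −78 °C without touching the aryl bromides, the hindered methyl ether or the diaryl ether, where hydrogenolysis would debrominate.

**Compound list**

1 | coumalic acid (2-oxo-2H-pyran-5-carboxylic acid) | O=C1C=CC(C(=O)O)=CO1 | starting material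
2 | 3-bromo-2-oxo-2H-pyran-5-carboxylic acid | O=C1OC=C(C(=O)O)C=C1Br | intermediate
3 | 3,5-dibromo-2H-pyran-2-one | O=C1OC=C(Br)C=C1Br | intermediate
4 | 2-hydroxy-5-methoxybenzaldehyde | COc1ccc(O)c(C=O)c1 | starting material
5 | benzyl bromide | BrCc1ccccc1 | starting material
6 | 2-(benzyloxy)-5-methoxybenzaldehyde | COc1ccc(OCc2ccccc2)c(C=O)c1 | intermediate
7 | 2-(benzyloxy)-5-methoxyphenyl formate | COc1ccc(OCc2ccccc2)c(OC=O)c1 | intermediate
8 | 2-(benzyloxy)-5-methoxyphenol | COc1ccc(OCc2ccccc2)c(O)c1 | intermediate
9 | 2-(benzyloxy)-4-bromo-5-methoxyphenol | COc1c(Br)cc(OCc2ccccc2)c(O)c1 | intermediate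
10 | 6-(benzyloxy)-2,4-dibromo-3-methoxyphenol | COc1c(Br)cc(OCc2ccccc2)c(O)c1Br | intermediate
11 | 1,2-dibromoethane | BrCCBr | starting material
12 | 1-(benzyloxy)-3,5-dibromo-2-(2-bromoethoxy)-4-methoxybenzene | COc1c(Br)cc(OCc2ccccc2)c(OCCBr)c1Br | intermediate
13 | 1-(benzyloxy)-3,5-dibromo-2-(ethenyloxy)-4-methoxybenzene | COc1c(Br)cc(OCc2ccccc2)c(OC=C)c1Br | intermediate
14 | 1-(benzyloxy)-3,5-dibromo-2-(1,2-dibromoethoxy)-4-methoxybenzene (racemic, one enantiomer drawn) | COc1c(Br)cc(OCc2ccccc2)c(O[C@H](Br)CBr)c1Br | intermediate
15 | 1-(benzyloxy)-3,5-dibromo-2-{[(Z)-2-bromoethenyl]oxy}-4-methoxybenzene | COc1c(Br)cc(OCc2ccccc2)c(O/C=C\Br)c1Br | intermediate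
16 | 1-(benzyloxy)-3,5-dibromo-2-(ethynyloxy)-4-methoxybenzene | C#COc1c(OCc2ccccc2)cc(Br)c(OC)c1Br | intermediate
17 | 5-[6-(benzyloxy)-2,4-dibromo-3-methoxyphenoxy]-4,7-dibromo-2-oxabicyclo[2.2.2]octa-5,7-dien-3-one (racemic, one enantiomer drawn) | O=C1O[C@@H]2C=C(Oc3c(OCc4ccccc4)cc(Br)c(OC)c3Br)[C@@]1(Br)C=C2Br | intermediate
18 | 1-(benzyloxy)-3,5-dibromo-2-(2,4-dibromophenoxy)-4-methoxybenzene | COc1c(Br)cc(OCc2ccccc2)c(Oc2ccc(Br)cc2Br)c1Br | intermediate
19 | dichloro[3,5-dibromo-2-(2,4-dibromophenoxy)-4-methoxyphenoxy]borane | COc1c(Br)cc(OB(Cl)Cl)c(Oc2ccc(Br)cc2Br)c1Br | intermediate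
20 | 3,5-dibromo-2-(2,4-dibromophenoxy)-4-methoxyphenol (CNP0140065.0) | COc1c(Br)cc(O)c(Oc2ccc(Br)cc2Br)c1Br | target

**Count and risks**

Total step count: 10. Longest linear sequence: 9 steps (steps 2 to 10, from 2-hydroxy-5-methoxybenzaldehyde); step 1 supplies the pyrone for the convergent step 9.

Steps most likely to fail:

1. Step 9 (Proposed new method). The terminal aryl ynol ether may polymerise or dimerise faster than it adds to the pyrone, the crowded transition state (ring A is substituted on both sides of the ether oxygen) may slow the cycloaddition further, or the addition may take the opposite orientation. The fallback uses known chemistry and gives up the cycloaddition: it sets out from phenol 10 and comes back at 18. The phenoxide of 10 (NaOH, water–dioxane, reflux, or KOtBu in THF) would be O-arylated without any transition metal by bis(2,4-dibromophenyl)iodonium chloride F1. F1 is made from commercial 1,3-dibromobenzene with I2 and NaIO3 in H2SO4 and precipitated with NaCl. This is an established way to polybrominated diphenyl ethers, and the aryl bromides are not touched.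

2. Step 8. The ynol ether may be lost during its formation and work-up through polymerisation or through addition of tert-butoxide across the triple bond, and any residual E isomer of 15 would eliminate only sluggishly. The fallback avoids the free alkyne; it sets out from bromovinyl ether 15 and comes back at 18. The thermally robust 15 would itself be heated with pyrone 3 (toluene or xylene, 110–130 °C, 2,6-lutidine present). The cycloaddition, in the same orientation, should give 5-aryloxy-4,6,7-tribromo-2-oxabicyclo[2.2.2]oct-7-en-3-one F2. Loss of CO2 leads to the cis-2,4,6-tribromocyclohexa-2,4-dien-1-yl aryl ether F3, in which the hydrogen on the aryloxy carbon is anti to the neighbouring bromine. Elimination of HBr, with bromide a far better leaving group than the aryloxide, then aromatises ring B to 18.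

3. Step 7. Bromine may attack ring A or the benzyl ring instead of adding to the vinyl ether, and the α-bromo ether 14 may be hydrolysed or substituted instead of eliminating. The fallback moves the oxidation to after ring closure; it sets out from vinyl ether 13 and comes back at 18. Vinyl ether 13 would be combined with pyrone 3 in the way known for this pyrone and vinyl ethers (toluene, 50–80 °C) to give 5-aryloxy-4,7-dibromo-2-oxabicyclo[2.2.2]oct-7-en-3-one F4. Heating F4 with DDQ (toluene, 110 °C) should extrude CO2 to the 2,4-dibromocyclohexa-2,4-dien-1-yl aryl ether F5. F5 is dehydrogenated as it forms, before it can lose the phenol, to give 18.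

Further compounds

F1 | step 9 | bis(2,4-dibromophenyl)iodonium chloride | [Cl-].Brc1ccc([I+]c2ccc(Br)cc2Br)c(Br)c1
F2 | step 8 | 5-[6-(benzyloxy)-2,4-dibromo-3-methoxyphenoxy]-4,6,7-tribromo-2-oxabicyclo[2.2.2]oct-7-en-3-one (racemic, cis and endo isomer drawn) | O=C1O[C@H]2C(Br)=C[C@]1(Br)[C@H](Oc3c(OCc4ccccc4)cc(Br)c(OC)c3Br)[C@@H]2Br
F3 | step 8 | 1-(benzyloxy)-3,5-dibromo-4-methoxy-2-[(cis-2,4,6-tribromocyclohexa-2,4-dien-1-yl)oxy]benzene (racemic) | C1=C(Br)C=C(Br)[C@H](Oc2c(OCc3ccccc3)cc(Br)c(OC)c2Br)[C@@H]1Br
F4 | step 7 | 5-[6-(benzyloxy)-2,4-dibromo-3-methoxyphenoxy]-4,7-dibromo-2-oxabicyclo[2.2.2]oct-7-en-3-one (racemic, endo isomer drawn) | O=C1O[C@H]2C(Br)=C[C@]1(Br)[C@H](Oc3c(OCc4ccccc4)cc(Br)c(OC)c3Br)C2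
F5 | step 7 | 1-(benzyloxy)-3,5-dibromo-2-[(2,4-dibromocyclohexa-2,4-dien-1-yl)oxy]-4-methoxybenzene (racemic) | C1=C(Br)C=C(Br)[C@H](Oc2c(OCc3ccccc3)cc(Br)c(OC)c2Br)C1
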